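**Abbreviations:** TIPS = triisopropylsilyl, TBS = tert-butyldimethylsilyl, TES = triethylsilyl. Atom numbers are those of the 2,3-dihydrobenzofuran (O1, C2, C3, C3a–C7a). C9/O9 are the oxymethyl carbon and oxygen on C3, ring A is the benzo ring, and ring B is the 4-hydroxy-3-methoxyphenyl group on C2.

## The problem

Target 25 is an 8–5′ neolignan, a 2-aryl-2,3-dihydrobenzofuran. Ring A carries a methoxy group at C7 and a 3-hydroxypropyl chain at C5, ring B sits on C2, and C9 on C3 is esterified with (E)-p-coumaric acid. There are only two stereocentres, C2 (R) and C3 (S), in a trans relation, and they behave very differently. C2 is a benzylic ether carbon para to the free 4-OH of ring B and ionises easily. C3 is configurationally stable once C9 is at the alcohol oxidation level, but is an acidic α-aryl position while C9 is a carbonyl. C3 is therefore the centre to set absolutely, and C2 is best set last under the control of C3. After ring closure the C2–O1 bond is threatened by strong acid, hydrogenolysis and oxidants, the cinnamate ester and its E double bond by base, nucleophiles and hydrogenation, and the free phenols by oxidation. Two primary hydroxyls (O9 and the propanol terminus) and two kinds of phenol must be told apart so that only O9 is acylated. The enabling feature is that C2 lies para to the ring B phenol and five atoms from the phenolic oxygen of ring A. Loss of a leaving group from C2 gives a planar para-quinone methide, and the ring A oxygen (the future O1) can add to C2 and close the dihydrofuran with C3 deciding the face.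

## Retrosynthesis

**Ester and chain hydroxyl (25 ⇒ 24 ⇒ 22 + 23).** The O9–acyl bond is cut last, so the base- and reduction-sensitive cinnamate is present only in the final two steps. The propanol oxygen is kept as a TIPS ether in 24, so O9 is the only free aliphatic hydroxyl when p-coumaric acid 23 is attached to alcohol 22. A Mitsunobu esterification is asked for because it pairs a carboxylic acid with an aliphatic alcohol and leaves the three phenols alone; no phenol protection of 22 or 23 is then needed.

**O1–C2 (22 ⇒ 20).** Cutting the aryl ether bond at C2 opens the only heterocycle and removes the only labile stereocentre. The neighbouring cuts (C2–C3 or C3–C3a with the ring intact) would require C2 to be set and preserved through later steps. Precursor 20 is an acyclic 1-aryl-2-(2-hydroxyaryl)propane-1,3-diol in which only C3 matters; the carbinol centre is erased on ionisation. The forward reaction must ionise the benzylic hydroxyl under mild acid, close the five-membered ring through the ring A phenol and deliver the 2,3-trans isomer without touching the alkyl TIPS ether. O9 is left free, because closures of this kind are known on free 1,3-diols; this avoids a selective protection and a later hydrogenolysis next to C2–O1.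

**C2–C3 (20 ⇒ 19 ⇒ 18 ⇒ 13 + 15).** Diol 20 comes from its bis(aryl silyl) ether 19, and 19 from reductive release of aldol adduct 18. The C2–C3 bond is an aldol bond between the arylacetyl imide 13 (ring A) and the protected vanillin 15 (ring B). An auxiliary aldol is preferred to a catalytic method because the α-aryl enolate is hindered and only Cα has to be right. The (R)-4-benzyl auxiliary gives Cα as R in 18, which is C3 (S) once C9 is reduced. Reduction with LiBH4 takes C9 out of the carbonyl level and freezes C3. Both phenols travel as aryl silyl ethers, which fluoride removes in the presence of the alkyl TIPS ether.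

**Imide and side chain of ring A (13 ⇒ 10 + 11; 10 ⇒ 9 ⇒ 7).** The N-acyl bond is cut to acid 10 and commercial auxiliary 11. The arylacetic acid is the oxidative cleavage product (via aldehyde 9) of the ortho-allyl arene 7, so the two-carbon acid unit comes from a three-carbon allyl group.

**Ring A substitution (7 ⇒ 6 ⇒ 4 ⇒ 3 ⇒ 1; 15 ⇒ 14).** Bis-silyl ether 7 comes from phenol-alcohol 6 in one silylation. The C3a–allyl bond of 6 is cut by a retro-Claisen rearrangement to allyl ether 4, which can only rearrange to the one free ortho position. Ether 4 comes from dihydroconiferyl alcohol 3, the hydroboration product of eugenol 1. Eugenol thus supplies ring A with the methoxy group, the phenol oxygen and the three-carbon chain already in place. Aldehyde 15 is silylated vanillin 14.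

## Roads not taken

**Alternative 1: ring A built by cycloaddition.**
- Cut: C3a–C4 and C7–C7a, so that ring A itself is assembled.
- Forward key step: a trans γ-lactone A2 carrying C2 and C3 is converted to its silyl ketene acetal A3, which adds to methyl 3-bromocoumalate A4; loss of CO2 and silanol aromatises the adduct to A1.
- Merits: the route is convergent, the pyrone fixes the regiochemistry of ring A, and both stereocentres are set in a lactone and never exposed to acid. In the timing of C2 this road is at least as good as the chosen one.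
- Weak points: ring A arrives with the wrong substituents. The bromide at C7 must become a methoxy group by a C–O coupling ortho to the ring oxygen. The ester at C5 must be homologated by two carbons to the hydroxypropyl chain. The O9 benzyl ether must later be removed by hydrogenolysis next to C2–O1. Lactone A2 also needs its own asymmetric synthesis with two centres.
- Comparison: the chosen plan takes ring A fully substituted from eugenol and spends its steps on stereochemistry and protecting groups only, which gives a much shorter functional-group endgame.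

**Alternative 2: temporary cyclopropane on a benzofuran.**
- Cut: C3–C9.
- Forward key step: benzofuran A6 is cyclopropanated at C2=C3 with ethyl diazoacetate A7 under CuOTf and a chiral bis(oxazoline), giving A5. The C2–C9 bond would later be opened as a donor–acceptor cyclopropane with introduction of ring B at C2, trans to the C3 substituent.
- Merits: C3 is set catalytically and A6 is a flat, easily made precursor. In chirality economy this road is better than a stoichiometric auxiliary.
- Weak points: after ring opening C3 carries CH2CO2Et, one carbon more than the oxymethyl group, so the ester carbon must be excised with installation of oxygen at C9. The opening must be selective for C2–C9, and the aryl nucleophile must react para to its hydroxyl. Enantioselection on an electron-rich benzofuran depends on catalyst tuning.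
- Comparison: the chosen plan has the exact carbon count at C9 from the outset and its auxiliary 11 is recovered in step 10.

**Alternative 3: rhodium carbenoid C–H insertion.**
- Cut: C2–C3.
- Forward key step: the ring A aryldiazoacetate A9 with Rh2(S-PTTL)4 inserts into the benzylic C–H bond of its ortho benzyl ether, closing the ring to the cis ester A8 with C2 as in the target. Base epimerisation at C3 would give the trans ester A10, and reduction would give the O9 alcohol.
- Merits: as a bond-forming step it is the stronger one. It makes a C–C bond and the ring in one catalytic enantioselective operation, the ester is C9 at a directly reducible level, and it could branch from acid 10 with a similar step count.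
- Weak points: the kinetic product is cis. The epimerisation at C3 runs through an ester enolate with the ring oxygen as a β-leaving group, so ring opening and re-closure can erode C2. The O-benzylation needed to reach A9 uses an electrophile that is itself prone to quinone methide formation, and a diazo compound and a costly catalyst are required.
- Comparison: the chosen plan reaches the trans isomer directly under acid with no base at an eliminable centre, controls C3 at auxiliary level with separable diastereomers, and tolerates any mixture at the carbinol centre.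

Key step: step 12

## Route

Remark on the chemistry: the target is taken as the (2R,3S), 2,3-trans isomer. The carbinol configuration of the ring-closure precursor 20 is immaterial because it is erased in step 12.

Step 1
Reactants: 1 eugenol (4-allyl-2-methoxyphenol)
Product: 3 dihydroconiferyl alcohol (4-(3-hydroxypropyl)-2-methoxyphenol), via bis(9-BBN) adduct 2 (not isolated)
Conditions: 9-BBN (2.2 equiv), THF, 0 → 60 °C; then NaOH aq, H2O2, 0 °C → rt
Reagents that add atoms: hydrogen peroxide, OO (oxygen of the new hydroxyl); 9-BBN, B1C2CCCC1CCC2 (boron and carbon held only in intermediate 2)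
Why: Anti-Markovnikov hydroboration–oxidation of a terminal alkene; 9-BBN gives the primary borane almost exclusively, and the phenol is only borylated (hence two equivalents) and is released again in the alkaline peroxide work-up.

Step 2
Reactants: 3 dihydroconiferyl alcohol
Product: 4 3-[4-(allyloxy)-3-methoxyphenyl]propan-1-ol
Conditions: allyl bromide, K2CO3, acetone, reflux
Reagents that add atoms: allyl bromide, C=CCBr
Why: Williamson etherification; K2CO3 deprotonates only the phenol, so the primary alcohol stays free.

Step 3
Reactants: 4 3-[4-(allyloxy)-3-methoxyphenyl]propan-1-ol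
Product: 6 2-allyl-4-(3-hydroxypropyl)-6-methoxyphenol, via ortho-dienone 5 (not isolated)
Conditions: PhNEt2, 190 °C
Reagents that add atoms: none
Why: Aromatic Claisen rearrangement ([3,3]-sigmatropic shift, then tautomerisation of dienone 5); the para position is blocked by the chain and the other ortho position by the methoxy group, so the allyl group can only settle on the carbon that becomes C3a.

Step 4
Reactants: 6 2-allyl-4-(3-hydroxypropyl)-6-methoxyphenol
Product: 7 triisopropyl{2-allyl-6-methoxy-4-[3-(triisopropylsilyloxy)propyl]phenoxy}silane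
Conditions: TIPSOTf (2.3 equiv), 2,6-lutidine, CH2Cl2, 0 °C → rt
Reagents that add atoms: triisopropylsilyl triflate, CC(C)[Si](OS(=O)(=O)C(F)(F)F)(C(C)C)C(C)C
Why: Silyl triflate silylation; TIPSOTf is reactive enough for the doubly ortho-substituted phenol and caps the primary alcohol in the same operation, and the bulky aryl silyl ether resists migration to neighbouring alkoxides later.

Step 5
Reactants: 7 bis-TIPS ether of 6
Product: 9 2-{3-methoxy-2-(triisopropylsilyloxy)-5-[3-(triisopropylsilyloxy)propyl]phenyl}acetaldehyde, via vicinal diol 8 (not isolated)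
Conditions: OsO4 (2 mol %), NaIO4, 2,6-lutidine, dioxane/H2O (3:1), rt
Reagents that add atoms: osmium tetroxide, O=[Os](=O)(=O)=O (delivers the oxygen of diol 8 and of the aldehyde, re-formed by NaIO4); sodium periodate, [Na+].[O-]I(=O)(=O)=O
Why: Lemieux–Johnson oxidative cleavage (catalytic dihydroxylation, then periodate glycol cleavage); it spares the electron-rich arene that ozone could attack, and 2,6-lutidine suppresses over-oxidation; the aldehyde is used crude.

Step 6
Reactants: 9 arylacetaldehyde
Product: 10 2-{3-methoxy-2-(triisopropylsilyloxy)-5-[3-(triisopropylsilyloxy)propyl]phenyl}acetic acid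
Conditions: NaClO2, NaH2PO4, 2-methyl-2-butene, t-BuOH/H2O, 0 °C → rt
Reagents that add atoms: sodium chlorite, [Na+].[O-]Cl=O
Why: Pinnick oxidation of an aldehyde to the acid under buffered conditions that leave silyl ethers and the arene alone; 2-methyl-2-butene scavenges HOCl.

Step 7
Reactants: 10 arylacetic acid; 11 (R)-4-benzyloxazolidin-2-one
Product: 13 (R)-4-benzyl-3-(2-{3-methoxy-2-(triisopropylsilyloxy)-5-[3-(triisopropylsilyloxy)propyl]phenyl}acetyl)oxazolidin-2-one, via mixed pivalic anhydride 12 (not isolated)
Conditions: PivCl, Et3N, THF, −20 °C; then 11, LiCl, −20 °C → rt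
Reagents that add atoms: pivaloyl chloride, CC(C)(C)C(=O)Cl (held only in intermediate 12)
Why: N-Acylation of an Evans oxazolidinone through the mixed pivalic anhydride with LiCl/Et3N activation; the oxazolidinone attacks the less hindered arylacetyl carbonyl.

Step 8
Reactants: 14 vanillin
Product: 15 4-(tert-butyldimethylsilyloxy)-3-methoxybenzaldehyde
Conditions: TBSCl, imidazole, DMF, rt
Reagents that add atoms: tert-butyldimethylsilyl chloride, CC(C)(C)[Si](C)(C)Cl
Why: Imidazole-promoted silylation of a phenol; the aryl silyl ether survives the boron aldol and the hydride reduction and is removed later together with the aryl TIPS ether.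

Step 9
Reactants: 13 arylacetyl imide; 15 O-TBS vanillin
Product: 18 (R)-4-benzyl-3-[(2R,3R)-3-hydroxy-3-[4-(tert-butyldimethylsilyloxy)-3-methoxyphenyl]-2-{3-methoxy-2-(triisopropylsilyloxy)-5-[3-(triisopropylsilyloxy)propyl]phenyl}propanoyl]oxazolidin-2-one, via dibutylboron Z-enolate 16 (not isolated), via dibutylboron aldolate 17 (not isolated)
Conditions: Bu2BOTf, iPr2NEt, CH2Cl2, −78 → 0 °C; 15, −78 → 0 °C; pH 7 buffer, MeOH, H2O2, 0 °C
Reagents that add atoms: dibutylboron triflate, CCCCB(CCCC)OS(=O)(=O)C(F)(F)F (boron and butyl groups held only in intermediates 16 and 17)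
Why: Evans syn-aldol reaction: soft enolisation gives the Z boron enolate, which adds to 15 through a closed chair transition state on the face away from the benzyl group of the (R)-auxiliary. This sets Cα (the future C3) as R in 18, which becomes S once C9 is reduced, and the carbinol as R; only the Cα configuration is carried into the target.

Step 10
Reactants: 18 syn-aldol adduct
Product: 19 (1R,2S)-1-[4-(tert-butyldimethylsilyloxy)-3-methoxyphenyl]-2-{3-methoxy-2-(triisopropylsilyloxy)-5-[3-(triisopropylsilyloxy)propyl]phenyl}propane-1,3-diol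
Conditions: LiBH4, MeOH (1 equiv), THF, 0 °C
Reagents that add atoms: none
Why: Reductive removal of the oxazolidinone by hydride attack at the exocyclic imide carbonyl gives the 1,3-diol and returns auxiliary 11; C3 can no longer epimerise once C9 is an alcohol.

Step 11
Reactants: 19 bis(aryl silyl) diol
Product: 20 (1R,2S)-1-(4-hydroxy-3-methoxyphenyl)-2-{2-hydroxy-3-methoxy-5-[3-(triisopropylsilyloxy)propyl]phenyl}propane-1,3-diol
Conditions: TBAF (2.2 equiv), AcOH (2.5 equiv), THF, 0 °C
Reagents that add atoms: none
Why: Chemoselective fluoride cleavage of aryl silyl ethers: the phenoxide leaving groups make both aryl O–Si bonds far more labile than the primary alkyl TIPS ether, and the acetic acid buffer keeps the para-hydroxybenzyl alcohol from eliminating.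

Step 12
Reactants: 20 tetrahydroxy precursor (the 1S carbinol epimer, if present, reacts identically)
Product: 22 4-{(2R,3S)-3-(hydroxymethyl)-7-methoxy-5-[3-(triisopropylsilyloxy)propyl]-2,3-dihydro-1-benzofuran-2-yl}-2-methoxyphenol, via para-quinone methide 21 (not isolated)
Conditions: BF3·OEt2 (0.2 equiv), CH2Cl2, −40 → 0 °C
Reagents that add atoms: none
Why: BF3·OEt2 ionises the benzylic hydroxyl of 20 to a cation that is the O-protonated form of para-quinone methide 21; C2 is planar in both, so either carbinol epimer enters the same intermediate. The ring A phenol then adds to C2 (oxa-conjugate addition, 5-exo-trig: the ring O1–C2–C3–C3a–C7a forms and the attacked C2=C1′ bond lies outside it), ring B rearomatises and O1–C2 is formed. The closest known reaction type is the acid-mediated cyclisation of 1-aryl-2-(2-hydroxyaryl)propane-1,3-diols to trans-2-aryl-3-hydroxymethyl-2,3-dihydrobenzofurans, which is also the ring-forming half of phenylcoumaran biosynthesis. The new stereocentre C2 is controlled by C3 alone: in the closing transition state ring B avoids the C9 hydroxymethyl group, and because the product is itself a para-hydroxybenzyl aryl ether the closure is reversible under the acid, so any cis isomer re-ionises and drains to the more stable (2R,3S) trans isomer. The step needs diastereoselectivity at C2 (secured by the fixed C3 centre plus reversibility), chemoselectivity for the phenol oxygen over O9 (the only alternative ring is a strained, reversibly formed oxetane) and retention at C3 (no carbonyl flanks it, and catalytic acid at low temperature keeps proton loss from the cation slower than ring closure). The alkyl TIPS ether is expected to be inert to catalytic BF3·OEt2 at or below 0 °C.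

Step 13
Reactants: 22 dihydrobenzofuran alcohol; 23 (E)-p-coumaric acid
Product: 24 {(2R,3S)-2-(4-hydroxy-3-methoxyphenyl)-7-methoxy-5-[3-(triisopropylsilyloxy)propyl]-2,3-dihydro-1-benzofuran-3-yl}methyl (E)-3-(4-hydroxyphenyl)prop-2-enoate
Conditions: PPh3, DIAD, THF, 0 °C → rt
Reagents that add atoms: none
Why: Mitsunobu esterification, chemoselective for the pairing of carboxylic acid and aliphatic alcohol: only the acid is acidic enough to protonate the betaine and only the primary alcohol is activated as an alkoxyphosphonium ion, so the phenols of 22 and 23 need no protection. C9 is not a stereocentre, and the neutral conditions spare C2–O1 and the E alkene.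

Step 14
Reactants: 24 TIPS-protected ester
Product: 25 [(2R,3S)-2-(4-hydroxy-3-methoxyphenyl)-5-(3-hydroxypropyl)-7-methoxy-2,3-dihydro-1-benzofuran-3-yl]methyl (E)-3-(4-hydroxyphenyl)prop-2-enoate (CNP0202924.1)
Conditions: HF·pyridine, pyridine, THF, 0 °C → rt
Reagents that add atoms: none
Why: Fluoride cleavage of the primary TIPS ether with pyridine-buffered HF·pyridine, under which the cinnamate ester and the E alkene are stable; any reversible opening at C2 could only re-close to the trans isomer because C3 is untouched.

## Compound list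

1 | eugenol (4-allyl-2-methoxyphenol) | C=CCc1ccc(O)c(OC)c1 | starting material
2 | 9-{3-[4-(9-borabicyclo[3.3.1]nonan-9-yloxy)-3-methoxyphenyl]propyl}-9-borabicyclo[3.3.1]nonane (formed in the flask) | COc1cc(CCCB2C3CCCC2CCC3)ccc1OB1C2CCCC1CCC2 | intermediate
3 | dihydroconiferyl alcohol, 4-(3-hydroxypropyl)-2-methoxyphenol | COc1cc(CCCO)ccc1O | intermediate
4 | 3-[4-(allyloxy)-3-methoxyphenyl]propan-1-ol | COc1cc(CCCO)ccc1OCC=C | intermediate
5 | 6-allyl-4-(3-hydroxypropyl)-2-methoxycyclohexa-2,4-dien-1-one (formed in the flask) | COC1=CC(CCCO)=CC(CC=C)C1=O | intermediate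
6 | 2-allyl-4-(3-hydroxypropyl)-6-methoxyphenol | COc1cc(CCCO)cc(CC=C)c1O | intermediate
7 | triisopropyl{2-allyl-6-methoxy-4-[3-(triisopropylsilyloxy)propyl]phenoxy}silane | COc1cc(CCCO[Si](C(C)C)(C(C)C)C(C)C)cc(CC=C)c1O[Si](C(C)C)(C(C)C)C(C)C | intermediate
8 | 3-{3-methoxy-2-(triisopropylsilyloxy)-5-[3-(triisopropylsilyloxy)propyl]phenyl}propane-1,2-diol, racemic (formed in the flask) | COc1cc(CCCO[Si](C(C)C)(C(C)C)C(C)C)cc(CC(O)CO)c1O[Si](C(C)C)(C(C)C)C(C)C | intermediate
9 | 2-{3-methoxy-2-(triisopropylsilyloxy)-5-[3-(triisopropylsilyloxy)propyl]phenyl}acetaldehyde | COc1cc(CCCO[Si](C(C)C)(C(C)C)C(C)C)cc(CC=O)c1O[Si](C(C)C)(C(C)C)C(C)C | intermediate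
10 | 2-{3-methoxy-2-(triisopropylsilyloxy)-5-[3-(triisopropylsilyloxy)propyl]phenyl}acetic acid | COc1cc(CCCO[Si](C(C)C)(C(C)C)C(C)C)cc(CC(=O)O)c1O[Si](C(C)C)(C(C)C)C(C)C | intermediate
11 | (R)-4-benzyloxazolidin-2-one | O=C1N[C@H](Cc2ccccc2)CO1 | starting material
12 | mixed anhydride of acid 10 with pivalic acid (formed in the flask) | COc1cc(CCCO[Si](C(C)C)(C(C)C)C(C)C)cc(CC(=O)OC(=O)C(C)(C)C)c1O[Si](C(C)C)(C(C)C)C(C)C | intermediate
13 | (R)-4-benzyl-3-(2-{3-methoxy-2-(triisopropylsilyloxy)-5-[3-(triisopropylsilyloxy)propyl]phenyl}acetyl)oxazolidin-2-one | COc1cc(CCCO[Si](C(C)C)(C(C)C)C(C)C)cc(CC(=O)N2[C@H](Cc3ccccc3)COC2=O)c1O[Si](C(C)C)(C(C)C)C(C)C | intermediate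
14 | vanillin | COc1cc(C=O)ccc1O | starting material
15 | 4-(tert-butyldimethylsilyloxy)-3-methoxybenzaldehyde | COc1cc(C=O)ccc1O[Si](C)(C)C(C)(C)C | intermediate
16 | (Z)-O-dibutylboryl enolate of imide 13 (formed in the flask) | CCCCB(CCCC)O/C(=C\c1cc(CCCO[Si](C(C)C)(C(C)C)C(C)C)cc(OC)c1O[Si](C(C)C)(C(C)C)C(C)C)N1[C@H](Cc2ccccc2)COC1=O | intermediate
17 | O-dibutylboryl aldolate of 18, (2R,3R) (formed in the flask) | O=C([C@H](c1cc(CCCO[Si](C(C)C)(C(C)C)C(C)C)cc(OC)c1O[Si](C(C)C)(C(C)C)C(C)C)[C@@H](OB(CCCC)CCCC)c1ccc(O[Si](C)(C)C(C)(C)C)c(OC)c1)N1[C@H](Cc2ccccc2)COC1=O | intermediate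
18 | (R)-4-benzyl-3-[(2R,3R)-3-hydroxy-3-[4-(tert-butyldimethylsilyloxy)-3-methoxyphenyl]-2-{3-methoxy-2-(triisopropylsilyloxy)-5-[3-(triisopropylsilyloxy)propyl]phenyl}propanoyl]oxazolidin-2-one | O=C([C@H](c1cc(CCCO[Si](C(C)C)(C(C)C)C(C)C)cc(OC)c1O[Si](C(C)C)(C(C)C)C(C)C)[C@@H](O)c1ccc(O[Si](C)(C)C(C)(C)C)c(OC)c1)N1[C@H](Cc2ccccc2)COC1=O | intermediate
19 | (1R,2S)-1-[4-(tert-butyldimethylsilyloxy)-3-methoxyphenyl]-2-{3-methoxy-2-(triisopropylsilyloxy)-5-[3-(triisopropylsilyloxy)propyl]phenyl}propane-1,3-diol | OC[C@H](c1cc(CCCO[Si](C(C)C)(C(C)C)C(C)C)cc(OC)c1O[Si](C(C)C)(C(C)C)C(C)C)[C@@H](O)c1ccc(O[Si](C)(C)C(C)(C)C)c(OC)c1 | intermediate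
20 | (1R,2S)-1-(4-hydroxy-3-methoxyphenyl)-2-{2-hydroxy-3-methoxy-5-[3-(triisopropylsilyloxy)propyl]phenyl}propane-1,3-diol | OC[C@H](c1cc(CCCO[Si](C(C)C)(C(C)C)C(C)C)cc(OC)c1O)[C@@H](O)c1ccc(O)c(OC)c1 | intermediate
21 | 4-[(2S)-3-hydroxy-2-{2-hydroxy-3-methoxy-5-[3-(triisopropylsilyloxy)propyl]phenyl}propylidene]-2-methoxycyclohexa-2,5-dien-1-one, the para-quinone methide (formed in the flask) | COC1=CC(=C[C@H](CO)c2cc(CCCO[Si](C(C)C)(C(C)C)C(C)C)cc(OC)c2O)C=CC1=O | intermediate
22 | 4-{(2R,3S)-3-(hydroxymethyl)-7-methoxy-5-[3-(triisopropylsilyloxy)propyl]-2,3-dihydro-1-benzofuran-2-yl}-2-methoxyphenol | COc1cc([C@@H]2Oc3c(OC)cc(CCCO[Si](C(C)C)(C(C)C)C(C)C)cc3[C@H]2CO)ccc1O | intermediate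
23 | (E)-p-coumaric acid | OC(=O)/C=C/c1ccc(O)cc1 | starting material
24 | {(2R,3S)-2-(4-hydroxy-3-methoxyphenyl)-7-methoxy-5-[3-(triisopropylsilyloxy)propyl]-2,3-dihydro-1-benzofuran-3-yl}methyl (E)-3-(4-hydroxyphenyl)prop-2-enoate | COc1cc([C@@H]2Oc3c(OC)cc(CCCO[Si](C(C)C)(C(C)C)C(C)C)cc3[C@H]2COC(=O)/C=C/c2ccc(O)cc2)ccc1O | intermediate
25 | [(2R,3S)-2-(4-hydroxy-3-methoxyphenyl)-5-(3-hydroxypropyl)-7-methoxy-2,3-dihydro-1-benzofuran-3-yl]methyl (E)-3-(4-hydroxyphenyl)prop-2-enoate | COc1cc([C@@H]2Oc3c(OC)cc(CCCO)cc3[C@H]2COC(=O)/C=C/c2ccc(O)cc2)ccc1O | target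

## Step count and risks

Total: 14 steps. Longest linear sequence: 13 steps (steps 1–7 and 9–14 from eugenol); step 8 is a one-step side branch.

**Step 12 (key step).** Three processes could compete with ring closure. The cation could fragment with loss of formaldehyde, pushed by the free O9, or be trapped by the primary hydroxyl of a second molecule. Proton loss from C3 would give a stilbene and, on re-protonation, erode the C3 configuration. The alkyl silyl ether could also be partly lost to the acid. Fallback: mask O9 before ionisation. Starting from 19, TBSCl and imidazole (CH2Cl2, 0 °C) should silylate only the primary hydroxyl to give the O9 tert-butyldimethylsilyl ether F1. TBAF/AcOH as in step 11 should free the two phenols to give the O9-silylated triol F2. Catalytic BF3·OEt2 should close it to the O9-silylated dihydrobenzofuran F3. PPTS in EtOH should then remove the primary TBS ether in the presence of the primary TIPS ether, rejoining the route at 22.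

**Step 9.** The hindered α-aryl boron enolate may add slowly to the electron-rich aldehyde, the adduct may revert by retro-aldol cleavage on work-up, and facial selectivity at Cα may erode if the enolate reacts through an open transition state. Fallback: a titanium enolate on a different auxiliary. Starting from acid 10, coupling with (R)-4-benzylthiazolidine-2-thione (EDC·HCl, DMAP) should give the N-acyl thiazolidinethione F4. Its enolate formed with TiCl4, iPr2NEt and N-methylpyrrolidinone (conditions favouring the non-chelated, Evans-syn mode) should add to 15 to give the syn-aldol thiazolidinethione adduct F5. NaBH4 in THF/EtOH should cleave the auxiliary reductively and rejoin the route at 19.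

**Step 10.** The lithium aldolate may undergo retro-aldol fragmentation before hydride delivery, and the ring A silyl group may migrate to a neighbouring alkoxide. Fallback: cap the carbinol first. Starting from 18, TESOTf and 2,6-lutidine should give the O-triethylsilyl aldol imide F6. LiBH4 should then give the O-triethylsilyl primary alcohol F7 without an alkoxide at the carbinol. TBAF/AcOH with one more equivalent than in step 11 should remove the TES ether together with the two aryl silyl ethers, rejoining the route at 20.

**Step 13.** A phenol may compete as nucleophile (aryl ether formation or oligomerisation of the coumaric acid), and displacement at the β-branched C9 may be slow. Fallback: acylate through protected phenols and unmask them selectively. Starting from 22, Ac2O with aqueous NaOH at 0 °C should acetylate only the phenoxide to give the ring B aryl acetate F8. p-Coumaric acid 23 is acetylated (Ac2O, pyridine) to (E)-4-acetoxycinnamic acid F9. Carbodiimide esterification of F8 with F9 (EDC·HCl, DMAP, CH2Cl2) should give the diacetate ester F10. Pyrrolidine in CH2Cl2 should cleave the two aryl acetates and leave the alkyl cinnamate, rejoining the route at 24.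

## Further compounds

F1 | step 12 | (1R,2S)-3-(tert-butyldimethylsilyloxy)-1-[4-(tert-butyldimethylsilyloxy)-3-methoxyphenyl]-2-{3-methoxy-2-(triisopropylsilyloxy)-5-[3-(triisopropylsilyloxy)propyl]phenyl}propan-1-ol | CC(C)(C)[Si](C)(C)OC[C@H](c1cc(CCCO[Si](C(C)C)(C(C)C)C(C)C)cc(OC)c1O[Si](C(C)C)(C(C)C)C(C)C)[C@@H](O)c1ccc(O[Si](C)(C)C(C)(C)C)c(OC)c1
F2 | step 12 | (1R,2S)-3-(tert-butyldimethylsilyloxy)-1-(4-hydroxy-3-methoxyphenyl)-2-{2-hydroxy-3-methoxy-5-[3-(triisopropylsilyloxy)propyl]phenyl}propan-1-ol | CC(C)(C)[Si](C)(C)OC[C@H](c1cc(CCCO[Si](C(C)C)(C(C)C)C(C)C)cc(OC)c1O)[C@@H](O)c1ccc(O)c(OC)c1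
F3 | step 12 | 4-{(2R,3S)-3-[(tert-butyldimethylsilyloxy)methyl]-7-methoxy-5-[3-(triisopropylsilyloxy)propyl]-2,3-dihydro-1-benzofuran-2-yl}-2-methoxyphenol | COc1cc([C@@H]2Oc3c(OC)cc(CCCO[Si](C(C)C)(C(C)C)C(C)C)cc3[C@H]2CO[Si](C)(C)C(C)(C)C)ccc1O
F4 | step 9 | (R)-4-benzyl-3-(2-{3-methoxy-2-(triisopropylsilyloxy)-5-[3-(triisopropylsilyloxy)propyl]phenyl}acetyl)thiazolidine-2-thione | COc1cc(CCCO[Si](C(C)C)(C(C)C)C(C)C)cc(CC(=O)N2[C@H](Cc3ccccc3)CSC2=S)c1O[Si](C(C)C)(C(C)C)C(C)C
F5 | step 9 | (R)-4-benzyl-3-[(2R,3R)-3-hydroxy-3-[4-(tert-butyldimethylsilyloxy)-3-methoxyphenyl]-2-{3-methoxy-2-(triisopropylsilyloxy)-5-[3-(triisopropylsilyloxy)propyl]phenyl}propanoyl]thiazolidine-2-thione | O=C([C@H](c1cc(CCCO[Si](C(C)C)(C(C)C)C(C)C)cc(OC)c1O[Si](C(C)C)(C(C)C)C(C)C)[C@@H](O)c1ccc(O[Si](C)(C)C(C)(C)C)c(OC)c1)N1[C@H](Cc2ccccc2)CSC1=S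
F6 | step 10 | O-triethylsilyl ether of aldol adduct 18 | O=C([C@H](c1cc(CCCO[Si](C(C)C)(C(C)C)C(C)C)cc(OC)c1O[Si](C(C)C)(C(C)C)C(C)C)[C@@H](O[Si](CC)(CC)CC)c1ccc(O[Si](C)(C)C(C)(C)C)c(OC)c1)N1[C@H](Cc2ccccc2)COC1=O
F7 | step 10 | (2S,3R)-3-[4-(tert-butyldimethylsilyloxy)-3-methoxyphenyl]-2-{3-methoxy-2-(triisopropylsilyloxy)-5-[3-(triisopropylsilyloxy)propyl]phenyl}-3-(triethylsilyloxy)propan-1-ol | OC[C@H](c1cc(CCCO[Si](C(C)C)(C(C)C)C(C)C)cc(OC)c1O[Si](C(C)C)(C(C)C)C(C)C)[C@@H](O[Si](CC)(CC)CC)c1ccc(O[Si](C)(C)C(C)(C)C)c(OC)c1
F8 | step 13 | 4-{(2R,3S)-3-(hydroxymethyl)-7-methoxy-5-[3-(triisopropylsilyloxy)propyl]-2,3-dihydro-1-benzofuran-2-yl}-2-methoxyphenyl acetate | COc1cc([C@@H]2Oc3c(OC)cc(CCCO[Si](C(C)C)(C(C)C)C(C)C)cc3[C@H]2CO)ccc1OC(C)=O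
F9 | step 13 | (E)-4-acetoxycinnamic acid | CC(=O)Oc1ccc(/C=C/C(O)=O)cc1
F10 | step 13 | {(2R,3S)-2-(4-acetoxy-3-methoxyphenyl)-7-methoxy-5-[3-(triisopropylsilyloxy)propyl]-2,3-dihydro-1-benzofuran-3-yl}methyl (E)-3-(4-acetoxyphenyl)prop-2-enoate | COc1cc([C@@H]2Oc3c(OC)cc(CCCO[Si](C(C)C)(C(C)C)C(C)C)cc3[C@H]2COC(=O)/C=C/c2ccc(OC(C)=O)cc2)ccc1OC(C)=O
A1 | alternative 1 | methyl trans-3-(benzyloxymethyl)-7-bromo-2-[4-(tert-butyldimethylsilyloxy)-3-methoxyphenyl]-2,3-dihydrobenzofuran-5-carboxylate, C2 and C3 as in the target | COc1cc([C@@H]2Oc3c(Br)cc(C(=O)OC)cc3[C@H]2COCc2ccccc2)ccc1O[Si](C)(C)C(C)(C)C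
A2 | alternative 1 | trans-4-(benzyloxymethyl)-5-[4-(tert-butyldimethylsilyloxy)-3-methoxyphenyl]dihydrofuran-2(3H)-one, both centres as in the target | COc1cc([C@@H]2OC(=O)C[C@H]2COCc2ccccc2)ccc1O[Si](C)(C)C(C)(C)C
A3 | alternative 1 | tert-butyldimethylsilyl ketene acetal of lactone A2 | COc1cc([C@@H]2OC(O[Si](C)(C)C(C)(C)C)=C[C@H]2COCc2ccccc2)ccc1O[Si](C)(C)C(C)(C)C
A4 | alternative 1 | methyl 3-bromocoumalate (methyl 3-bromo-2-oxo-2H-pyran-5-carboxylate) | COC(=O)C1=COC(=O)C(Br)=C1
A5 | alternative 2 | ethyl exo-cyclopropa[b]benzofuran-1-carboxylate bearing 7-methoxy and 5-[3-(triisopropylsilyloxy)propyl], C3 as in the target | CCOC(=O)[C@@H]1[C@H]2Oc3c(OC)cc(CCCO[Si](C(C)C)(C(C)C)C(C)C)cc3[C@@H]12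
A6 | alternative 2 | 7-methoxy-5-[3-(triisopropylsilyloxy)propyl]-1-benzofuran | COc1cc(CCCO[Si](C(C)C)(C(C)C)C(C)C)cc2ccoc12
A7 | alternative 2 | ethyl diazoacetate | CCOC(=O)C=[N+]=[N-]
A8 | alternative 3 | methyl cis-2-[4-(tert-butyldimethylsilyloxy)-3-methoxyphenyl]-7-methoxy-5-[3-(triisopropylsilyloxy)propyl]-2,3-dihydrobenzofuran-3-carboxylate, C2 as in the target | COc1cc([C@@H]2Oc3c(OC)cc(CCCO[Si](C(C)C)(C(C)C)C(C)C)cc3[C@@H]2C(=O)OC)ccc1O[Si](C)(C)C(C)(C)C
A9 | alternative 3 | methyl 2-diazo-2-{2-[4-(tert-butyldimethylsilyloxy)-3-methoxybenzyloxy]-3-methoxy-5-[3-(triisopropylsilyloxy)propyl]phenyl}acetate | COC(=O)C(=[N+]=[N-])c1cc(CCCO[Si](C(C)C)(C(C)C)C(C)C)cc(OC)c1OCc1ccc(O[Si](C)(C)C(C)(C)C)c(OC)c1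
A10 | alternative 3 | methyl trans-2-[4-(tert-butyldimethylsilyloxy)-3-methoxyphenyl]-7-methoxy-5-[3-(triisopropylsilyloxy)propyl]-2,3-dihydrobenzofuran-3-carboxylate, C2 and C3 as in the target | COc1cc([C@@H]2Oc3c(OC)cc(CCCO[Si](C(C)C)(C(C)C)C(C)C)cc3[C@H]2C(=O)OC)ccc1O[Si](C)(C)C(C)(C)C
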